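**Retrosynthetic overview**
1. Ring letters: A = central tetrasubstituted benzene, B = 4-oxyphenyl on ring A, C = 4-oxyphenyl on the alkyne, D = phenyl, E = cyclohexa-2,5-dienone. Ring E with its exocyclic C=C is the dehydrated form of a 4-hydroxyphenyl triaryl carbinol, so the endgame is PhLi addition (ring D) to diaryl ketone 14 and BBr3-triggered dehydration with O-deprotection.
2. Key disconnection: ring E is built from open-chain precursors by a Diels–Alder reaction and aromatisation. Ethynyl ketone 10 gives two ring carbons, and its C=O carbon becomes the exocyclic methylidene carbon. The 1-methoxy-3-silyloxydiene 12 gives four ring carbons and the ring oxygen.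
3. Enabling feature: in ring E the carbonyl oxygen lies 1,4 (para) to the ring carbon that carries the exocyclic C=C, and the ring is otherwise unsubstituted and symmetric. With the exocyclic carbon taken back to a ketone, ring E is a 4-oxygenated aroyl ring, which is the regiochemical output of a 2-silyloxydiene and a terminal ynone.
4. Ring A is bought as 2-bromo-4-chlorotoluene and dressed: formylation between the halogens, Sonogashira coupling at C–Br (ring C), Suzuki–Miyaura coupling at C–Cl (ring B), then ethynylation and oxidation to ynone 10.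
5. Order of ring events: A purchased; C and B attached; E formed by cycloaddition; D attached; E unmasked as the quinone methide.

Key step: step 7

Assumption: the target has no stereocentre, and the symmetric ring E gives the exocyclic C=C no E/Z descriptor; the hindered axis at ring A is taken as configurationally undefined, so racemic 9, 13 and 16 suffice.
Ar denotes the ring A fragment 4'-methoxy-3-[(4-methoxyphenyl)ethynyl]-4-methyl-[1,1'-biphenyl]-2-yl.

**Route**

Step 1
Reactants: 1 2-bromo-4-chlorotoluene
Product: 3 2-bromo-6-chloro-3-methylbenzaldehyde, via aryllithium 2 (not isolated)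
Conditions: LDA (1.1 equiv), THF, −78 °C; DMF, −78 to 0 °C; 1 M HCl
Reagents that add atoms: N,N-dimethylformamide (DMF), CN(C)C=O
Why: Directed ortho-lithiation and formylation: the C–H flanked by Br and Cl is by far the most acidic ring position, the aryllithium is held at −78 °C to prevent loss of LiBr to an aryne, and DMF places the future methylidene carbon between the two halogens.

Step 2
Reactants: 3 2-bromo-6-chloro-3-methylbenzaldehyde; 4 4-ethynylanisole
Product: 5 6-chloro-2-[(4-methoxyphenyl)ethynyl]-3-methylbenzaldehyde
Conditions: Pd(PPh3)2Cl2 (3 mol %), CuI (5 mol %), Et3N, THF, 50 °C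
Reagents that add atoms: none
Why: Sonogashira coupling: with a PPh3-ligated catalyst, oxidative addition into the formyl-activated C–Br bond is much faster than into C–Cl, so only the position next to the methyl group should be alkynylated.

Step 3
Reactants: 5 6-chloro-2-[(4-methoxyphenyl)ethynyl]-3-methylbenzaldehyde; 6 4-methoxyphenylboronic acid
Product: 7 4'-methoxy-3-[(4-methoxyphenyl)ethynyl]-4-methyl-[1,1'-biphenyl]-2-carbaldehyde (Ar–CHO)
Conditions: Pd(OAc)2 (3 mol %), SPhos (6 mol %), K3PO4, toluene/H2O, 90 °C
Reagents that add atoms: none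
Why: Suzuki–Miyaura coupling of the ortho-formyl-activated aryl chloride with an electron-rich biarylphosphine ligand; the aldehyde and the internal alkyne should be inert under these conditions.

Step 4
Reactants: 7 Ar–CHO; 8 ethynylmagnesium bromide
Product: 9 racemic 1-Ar-prop-2-yn-1-ol
Conditions: HC≡CMgBr (1.5 equiv), THF, 0 °C; sat. aq NH4Cl
Reagents that add atoms: none
Why: Grignard 1,2-addition of a small sp nucleophile to the hindered aldehyde; the carbinol stereocentre forms racemic and is erased in step 5.

Step 5
Reactants: 9 racemic 1-Ar-prop-2-yn-1-ol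
Product: 10 1-Ar-prop-2-yn-1-one (terminal ynone)
Conditions: Dess–Martin periodinane (1.3 equiv), CH2Cl2, 0 °C to rt
Reagents that add atoms: none
Why: Dess–Martin oxidation of the secondary benzylic-propargylic alcohol runs at or below room temperature without acid, base or nucleophile, which the conjugate-acceptor ynone and its ortho arylethynyl neighbour require.

Step 6
Reactants: 11 (E)-4-methoxybut-3-en-2-one
Product: 12 (E)-tert-butyl[(4-methoxybuta-1,3-dien-2-yl)oxy]dimethylsilane
Conditions: TBSOTf (1.1 equiv), Et3N (1.5 equiv), Et2O, 0 °C to rt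
Reagents that add atoms: tert-butyldimethylsilyl triflate (TBSOTf), CC(C)(C)[Si](C)(C)OS(=O)(=O)C(F)(F)F
Why: Silyl enol ether formation by soft enolisation at the methyl group, the only enolisable position, gives the cross-conjugated 2-silyloxydiene with the E enol ether double bond untouched.

Step 7
Reactants: 10 1-Ar-prop-2-yn-1-one; 12 (E)-tert-butyl[(4-methoxybuta-1,3-dien-2-yl)oxy]dimethylsilane
Product: 14 Ar–C(=O)–C6H4-4-OTBS, {4-[(tert-butyldimethylsilyl)oxy]phenyl}(Ar)methanone, via cycloadduct 13 (not isolated)
Conditions: 12 (2 equiv), toluene, 23 to 40 °C; then camphorsulfonic acid (5 mol %), 0 °C to rt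
Reagents that add atoms: none
Why: A thermal, concerted but asynchronous Diels–Alder reaction of normal electron demand between diene 12 and the terminal ynone of 10 should give cyclohexa-1,4-diene 13; acid then ionises its doubly allylic methoxy group and a proton leaves the ring CH2 (net 1,4-loss of methanol), giving the aromatic silyl ether 14. The closest known reaction type is the cycloaddition of 1-methoxy-3-silyloxybutadienes with propiolates and ethynyl ketones followed by aromatisation to para-oxygenated benzoates and aryl ketones. Ring E is closed by an intermolecular (4+2) cycloaddition in which both new C–C bonds form in the one event. The only new stereocentre, the methoxy-bearing carbon of racemic 13, is removed by the aromatisation, so no stereocontrol is needed. Regioselectivity is secured by matched polarisation: the CH2 terminus next to the silyloxy carbon (largest HOMO coefficient) bonds to the unsubstituted β-carbon of the ynone and the methoxy-bearing terminus to the α-carbon, which puts the oxygen para to the acyl group. Chemoselectivity for the ynone over the unactivated diarylalkyne, and over an intramolecular dehydro-Diels–Alder reaction between the two ortho alkynes that is expected only on strong heating, is secured by working at or below 40 °C without Lewis acid.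

Step 8
Reactants: 14 Ar–C(=O)–C6H4-4-OTBS; 15 phenyllithium
Product: 16 racemic Ar–C(OH)(Ph)–C6H4-4-OTBS, {4-[(tert-butyldimethylsilyl)oxy]phenyl}(Ar)(phenyl)methanol
Conditions: PhLi (2.0 equiv), THF, −78 to −20 °C; sat. aq NH4Cl
Reagents that add atoms: none
Why: Organolithium 1,2-addition to a non-enolisable diaryl ketone: PhLi is small and reactive enough for the carbonyl flanked by the ortho alkynyl and ortho aryl groups, low temperature keeps the lithium alkoxide from adding to the neighbouring alkyne, and the racemic carbinol centre is erased in step 9.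

Step 9
Reactants: 16 racemic Ar–C(OH)(Ph)–C6H4-4-OTBS
Product: 18 selaginellin A, via dimethyl ether 17 (not isolated)
Conditions: BBr3 (8 equiv), CH2Cl2, −78 °C to rt; H2O, 0 °C
Reagents that add atoms: none
Why: Lewis-acid ether cleavage combined with fuchsone-type dehydration: BBr3 ionises the tertiary carbinol to the triarylmethyl cation stabilised by the para silyloxy group, bromide removes the silyl group to give 17 as its boron complex, the two anisole methyl groups are then cleaved as MeBr, and hydrolysis releases the cross-conjugated dienone, the stable form of a 4-hydroxyphenyl diaryl carbinol.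

**Compound list**
1 | 2-bromo-4-chlorotoluene | Cc1ccc(Cl)cc1Br | starting material
2 | (2-bromo-6-chloro-3-methylphenyl)lithium | [Li]c1c(Cl)ccc(C)c1Br | intermediate
3 | 2-bromo-6-chloro-3-methylbenzaldehyde | Cc1ccc(Cl)c(C=O)c1Br | intermediate
4 | 4-ethynylanisole | C#Cc1ccc(OC)cc1 | starting material
5 | 6-chloro-2-[(4-methoxyphenyl)ethynyl]-3-methylbenzaldehyde | Cc1ccc(Cl)c(C=O)c1C#Cc1ccc(OC)cc1 | intermediate
6 | 4-methoxyphenylboronic acid | OB(O)c1ccc(OC)cc1 | starting material
7 | 4'-methoxy-3-[(4-methoxyphenyl)ethynyl]-4-methyl-[1,1'-biphenyl]-2-carbaldehyde | Cc1ccc(-c2ccc(OC)cc2)c(C=O)c1C#Cc1ccc(OC)cc1 | intermediate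
8 | ethynylmagnesium bromide | C#C[Mg]Br | starting material
9 | racemic 1-{4'-methoxy-3-[(4-methoxyphenyl)ethynyl]-4-methyl-[1,1'-biphenyl]-2-yl}prop-2-yn-1-ol | Cc1ccc(-c2ccc(OC)cc2)c(C(O)C#C)c1C#Cc1ccc(OC)cc1 | intermediate
10 | 1-{4'-methoxy-3-[(4-methoxyphenyl)ethynyl]-4-methyl-[1,1'-biphenyl]-2-yl}prop-2-yn-1-one | Cc1ccc(-c2ccc(OC)cc2)c(C(=O)C#C)c1C#Cc1ccc(OC)cc1 | intermediate
11 | (E)-4-methoxybut-3-en-2-one | CO/C=C/C(C)=O | starting material
12 | (E)-tert-butyl[(4-methoxybuta-1,3-dien-2-yl)oxy]dimethylsilane | CO/C=C/C(=C)O[Si](C)(C)C(C)(C)C | intermediate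
13 | racemic {4-[(tert-butyldimethylsilyl)oxy]-6-methoxycyclohexa-1,4-dien-1-yl}(Ar)methanone | Cc1ccc(-c2ccc(OC)cc2)c(C(=O)C2=CCC(O[Si](C)(C)C(C)(C)C)=CC2OC)c1C#Cc1ccc(OC)cc1 | intermediate
14 | {4-[(tert-butyldimethylsilyl)oxy]phenyl}(Ar)methanone | Cc1ccc(-c2ccc(OC)cc2)c(C(=O)c2ccc(O[Si](C)(C)C(C)(C)C)cc2)c1C#Cc1ccc(OC)cc1 | intermediate
15 | phenyllithium | [Li]c1ccccc1 | starting material
16 | racemic {4-[(tert-butyldimethylsilyl)oxy]phenyl}(Ar)(phenyl)methanol | Cc1ccc(-c2ccc(OC)cc2)c(C(O)(c2ccccc2)c2ccc(O[Si](C)(C)C(C)(C)C)cc2)c1C#Cc1ccc(OC)cc1 | intermediate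
17 | 4-[(Ar)(phenyl)methylidene]cyclohexa-2,5-dien-1-one (selaginellin A dimethyl ether) | Cc1ccc(-c2ccc(OC)cc2)c(C(=C2C=CC(=O)C=C2)c2ccccc2)c1C#Cc1ccc(OC)cc1 | intermediate
18 | selaginellin A, 4-[{4'-hydroxy-3-[(4-hydroxyphenyl)ethynyl]-4-methyl-[1,1'-biphenyl]-2-yl}(phenyl)methylidene]cyclohexa-2,5-dien-1-one | Cc1ccc(-c2ccc(O)cc2)c(C(=C2C=CC(=O)C=C2)c2ccccc2)c1C#Cc1ccc(O)cc1 | target

**Totals**
Total step count: 9. Longest linear sequence: 8 steps (steps 1, 2, 3, 4, 5, 7, 8, 9); step 6 is a one-step side branch.

**Steps most likely to fail**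

Step 7. The diene may be lost to hydrolysis or oligomerisation before it adds to the twisted, hindered ynone. If the mixture has to be heated, the ynone may cyclise with its ortho arylethynyl neighbour. The acid-induced aromatisation may also remove the silyl group along with methanol. The fallback brings the oxygenated ring in intact as a nucleophile instead of building it; it sets out from 7 and comes back at 14. [4-(tert-Butyldimethylsilyloxy)phenyl]magnesium bromide F1, made from commercial (4-bromophenoxy)(tert-butyl)dimethylsilane and Mg in THF, should add to aldehyde 7 to give the racemic diaryl carbinol Ar–CH(OH)–C6H4-4-OTBS F2. Dess–Martin oxidation of F2 should give ketone 14.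

Step 8. Steric shielding of the carbonyl by the two ortho substituents of ring A, together with deactivation by the para silyloxy group, may slow 1,2-addition. Attack of PhLi at silicon, or addition of the alkoxide to the neighbouring alkyne, could then take over. The fallback forms the C–phenyl bond by 1,6-conjugate addition at the aldehyde oxidation level; it sets out from 14 and comes back at 17. TBAF should cleave the silyl ether to the 4-hydroxyphenyl ketone F3. NaBH4 in MeOH/THF should reduce it to the 4-hydroxybenzhydrol F4. Catalytic TsOH over MgSO4 in CH2Cl2 should dehydrate F4 to the aryl-substituted para-quinone methide F5, which is used at once. PhMgBr in THF at −78 °C should add 1,6 with aromatisation to give the racemic 4-hydroxytriarylmethane F6. DDQ in CH2Cl2 should dehydrogenate F6 to quinone methide 17, which is then isolated and treated with BBr3 as in step 9.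

Step 9. The long-lived triarylmethyl cation sits next to the alkyne and ring B under a large excess of BBr3. Cation capture by these groups, HBr or bromoborane addition across the electron-rich diarylalkyne, and incomplete demethylation may all lower the outcome. The fallback separates ether cleavage from cation formation; it sets out from 14 and comes back at 18. BBr3 applied to ketone 14, where no carbinol is present, should give the trihydroxy ketone F7. TBSCl and imidazole in DMF should give the tris(silyl ether) ketone F8. PhLi at −78 °C should give the racemic tris(silyl ether) carbinol F9. HF·pyridine in THF should remove the three silyl groups and dehydrate the carbinol to 18 under mild, buffered acid.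

**Further compounds**
F1 | step 7 | [4-(tert-butyldimethylsilyloxy)phenyl]magnesium bromide | CC(C)(C)[Si](C)(C)Oc1ccc([Mg]Br)cc1
F2 | step 7 | racemic {4-[(tert-butyldimethylsilyl)oxy]phenyl}(Ar)methanol | Cc1ccc(-c2ccc(OC)cc2)c(C(O)c2ccc(O[Si](C)(C)C(C)(C)C)cc2)c1C#Cc1ccc(OC)cc1
F3 | step 8 | (4-hydroxyphenyl)(Ar)methanone | Cc1ccc(-c2ccc(OC)cc2)c(C(=O)c2ccc(O)cc2)c1C#Cc1ccc(OC)cc1
F4 | step 8 | racemic 4-[hydroxy(Ar)methyl]phenol | Cc1ccc(-c2ccc(OC)cc2)c(C(O)c2ccc(O)cc2)c1C#Cc1ccc(OC)cc1
F5 | step 8 | 4-[(Ar)methylidene]cyclohexa-2,5-dien-1-one | Cc1ccc(-c2ccc(OC)cc2)c(C=C2C=CC(=O)C=C2)c1C#Cc1ccc(OC)cc1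
F6 | step 8 | racemic 4-[(Ar)(phenyl)methyl]phenol | Cc1ccc(-c2ccc(OC)cc2)c(C(c2ccccc2)c2ccc(O)cc2)c1C#Cc1ccc(OC)cc1
F7 | step 9 | {4'-hydroxy-3-[(4-hydroxyphenyl)ethynyl]-4-methyl-[1,1'-biphenyl]-2-yl}(4-hydroxyphenyl)methanone | Cc1ccc(-c2ccc(O)cc2)c(C(=O)c2ccc(O)cc2)c1C#Cc1ccc(O)cc1
F8 | step 9 | tris(tert-butyldimethylsilyl) ether of F7 | Cc1ccc(-c2ccc(O[Si](C)(C)C(C)(C)C)cc2)c(C(=O)c2ccc(O[Si](C)(C)C(C)(C)C)cc2)c1C#Cc1ccc(O[Si](C)(C)C(C)(C)C)cc1
F9 | step 9 | racemic phenyl carbinol from F8 (tris-silyl analogue of 16) | Cc1ccc(-c2ccc(O[Si](C)(C)C(C)(C)C)cc2)c(C(O)(c2ccccc2)c2ccc(O[Si](C)(C)C(C)(C)C)cc2)c1C#Cc1ccc(O[Si](C)(C)C(C)(C)C)cc1
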